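All runs come from a simulation with constants of no real substance; scatter was added.

The constants of this flask are hidden, so turn the two earlier runs into times.

all flasks: substrate 0.050 M (fed, over 15 min); gas phase 6.2 mM (held)

|  | catalyst | remark | time |
|---|---|---|---|
| east | 0.05 mol% | run made earlier |  |
| west | 0.075 mol% | run made earlier |  |
| flask | 0.1 mol% |  | 1.0 h |

| run | time / min | target / % | substrate / % |
|---|---|---|---|
| east | 15.0 | 10.5 | 89.8 |
| east | 20.0 | 16.8 | 83.7 |
| east | 25.0 | 22.5 | 77.9 |
| east | 30.0 | 27.9 | 72.0 |
| east | 40.0 | 38.2 | 61.8 |
| west | 15.0 | 14.1 | 85.0 |
| west | 20.0 | 21.0 | 78.5 |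
| west | 25.0 | 28.0 | 71.8 |
| west | 30.0 | 34.6 | 64.4 |
| west | 40.0 | 46.9 | 54.0 |

(scatter of a reading: 0.5 percentage points)
- the best time, 1.0 h at the latest, for target
- the amount of target, in percent of the substrate charged, at that time
- at the start none of the gas is dissolved
- the numbers in the tables scatter by 0.5 percentage points (one standard deviation)
- steps thought possible: gas phase <-> dissolved gas; substrate + dissolved gas + catalyst -> catalyst + target

The east run's columns sum to 100 % at 40.0 min, so no loss shows and the limit is the time to take. The amount then rests on the turnover time: the minutes the whole charge would need at the pace held after the feed. It is 90.3 min in the east run and 76.2 min in the west run.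

How much does each number matter? Take west's pace first. At that pace my reckoning takes substrate from west's 85.0 % to 26.0 %, so target reaches 74.0 %. That rise is read with scatter 0.5 percentage points on 33 points.

Treat the turnover time as resistances in series: a part that ignores loading, plus a part falling with loading times substrate. That product is 1.38 times east's in the west run and 1.46 times east's in the flask. So the split hardly matters: 6.05 % of an error in it reaches the flask's pace.

The number itself, as read from the scattered runs, is 38.8 min, the gas time. The catalyst time of the flask at full substrate is 19.5 min.

The forecast gives 74 % at 1 h, and its grounds open with these words: “Treating the resistances as additive”.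

The flask gives 73.7 % at 1.00 h.

    gas phase ⇌ dissolved gas, rate k1*(csat - [dissolved gas]) (kL = 0.00400 s⁻¹)
    substrate + dissolved gas + catalyst → catalyst + target (k = 2500 M⁻² s⁻¹)

At 0.446 h dissolved gas in the flask has a half-life of 2.8 min by reaction, close to 2.89 min for uptake. At 0.500 h it stands at 0.00312 M, half of saturation. Gas time and catalyst time price the flask's fall in substrate, from 83.4 % at 0.250 h to 26.3 % at 1.00 h, at 44.7 min; the flask took 45.0 min. For the neighbour flask with 0.04 mol% catalyst, taking east's 89.8 % at 15.0 min as its start, they price the fall to 50.9 % at 1.00 h at 42.8 min. That neighbour ends with 49.1 % target.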